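## The problem

The target is a cyclohexene (numbered here C1 to C6) whose C1 carries a 7-methoxycoumarin-6-yl group (coumarin A), whose C2=C3 double bond bears a methyl group on C3, and whose quaternary C6 carries a methyl group and an (E)-ethenyl bridge Ca=Cb to C8 of a second 7-methoxycoumarin (coumarin B). The two stereocentres are contiguous, (1R,6R), with the aryl group and the styryl arm cis. C6 is quaternary and C1 has no acidifying neighbour, so neither can be corrected later and both must come out of one stereospecific event. Because the unit aryl–C1–C2=C3(CH3) lies next to a carbon-substituted C6, a single stereocentre at C3 can control both through a [3,3] shift and then vanish into the alkene. Fragile points are the two coumarin lactones (opened by hydroxide, attacked by hydride and organometallic reagents), the ring alkene (no hydrogenolysis; it will capture a cation at Cb), and the 1,5-diene C3=C2–C1–C6–Ca=Cb, which should not be heated once complete. Coumarin A has the easy 6,7-pattern, reached by electrophilic formylation of a resorcinol ether. Coumarin B has the hard one: methoxy at C7, Cb at C8 and the ring oxygen at C8a on three neighbouring carbons, with C8 wedged between two oxygens. That 1,2,3-array is what forms when 3-methoxybenzyne inserts into the C–O bond of a carboxylic acid (oxygen remote from methoxy, acyl carbon next to it), so the benzene ring of coumarin B can be built onto a C6 acetic acid side chain.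

## Retrosynthesis

**30 to 28 (through 29).** The Ca=Cb double bond is traced back to a ketone at Cb. Making the alkene last keeps the 1,5-diene away from the hot lactonisation that closes coumarin B. It also means that no cation or ortho-quinone methide is ever generated at Cb while a free phenol sits beside it. The forward steps are a 1,2-reduction that spares two coumarins (29) and a syn-elimination that can only take a hydrogen from Ca.

**28 to 25.** The pyranone of coumarin B is cut at C4a–C4 and at the lactone C–O bond. The forward reactions are ortho-formylation of the phenol (26), then Wittig olefination and lactonisation. In 25 only one position ortho to the hydroxyl is free, and it is para to methoxy, so the regiochemistry is not in doubt. The precursor has one ring fewer.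

**25 to 21 and 22 (key step).** The bonds C8–Cb and C8a–O are cut together. A phenol acylation would go para to oxygen. An aryl-metal route would put an organolithium next to coumarin A. A ready-made coumarin B piece would need functionality at its C8, which direct substitution does not reach. The aryne insertion uses the free acid 21 and the commercial silyl triflate 22 under fluoride alone. It is asked to put oxygen meta and Cb ortho to methoxy, and to transfer the acyl group to carbon instead of stopping at the aryl ester.

**21 to 16.** Coumarin A is removed in the same way as coumarin B: lactone C–O and C4a–C4 (20 from salicylaldehyde 18), the chelation-controlled unmasking of one phenol (18 from 17) and the formyl group (17 from 16). The acid is carried as an allyl ester, because its removal by zerovalent palladium needs neither hydroxide nor acid.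

**16 to 12.** The CH2 between C6 and the carboxyl group is taken out (Arndt–Eistert through 13, 14 and 15). This is accepted because the ring-forming step delivers the carboxyl directly on C6 and the Wolff shift moves a quaternary carbon with retention.

**12 to 9.** The C1–C6 bond is cut and C3–O is reconnected (Ireland–Claisen retron through 10 and 11). This is the simplifying cut: two contiguous stereocentres and the ring alkene become one tertiary carbinol centre in a monocyclic lactone. The forward reaction must pass through the boat array that the tether enforces and must stay concerted.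

**9 to 6 and 8.** The styryl double bond is cut by cross-metathesis. A Heck arylation would expose a tertiary allylic carboxylate to zerovalent palladium, which ionises such bonds; a ruthenium carbene does not. Styrene 8 is one Wittig step from aldehyde 7.

**6 to 1.** The C3 methyl of lactone 6 comes from enolate alkylation of 5. The lactone carbonyl comes from oxidation of lactol 4, and its carbon from a one-carbon Wittig homologation (3) of lactol 2. Lactol 2 is the ozonolysis product of (R)-linalool 1, which supplies the tertiary carbinol centre, its methyl and vinyl groups and three ring carbons.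

## Roads not taken

**Alternative 1:** The ring would be cut at C1–C6 and C2–C3. A chiral primary amine–thiourea would add the enamine of keto aldehyde A1 to nitrostyrene A2 (C1–C6). After addition of Et3N the nitronate would close onto the methyl ketone (C2–C3) to give nitro alcohol A3 with aryl cis to formyl.
- Merits: two achiral fragments, catalytic asymmetric induction, and the ring with both stereocentres in one flask. The C6 aldehyde can be homologated by one carbon without diazomethane, so the counterpart of ester 16 would be reached in fewer steps than the eight used here.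
- Weak points: the enamine of A1 carries two α-substituents of similar size (methyl and a 3-oxobutyl chain), so the geometry that fixes the quaternary C6 is poorly defined. The Henry closure adds two stereocentres that must be erased. Turning the β-nitro alcohol into the C2=C3 alkene regiospecifically costs two to three steps through an intermediate prone to retro-Henry cleavage.
- Comparison: this road is shorter and catalytic, which the chosen plan cannot match. The chosen plan sets against it that both stereocentres and the alkene position come from one purchased stereocentre by a shift whose geometry a ring dictates.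

**Alternative 2:** The aryl–C1 bond would be cut, with the C6 carboxyl as tether. BF3·OEt2 would ionise the tertiary allylic alcohol of aryl ester A4. The tethered ring would attack the allyl cation at C1 through its carbon para to methoxy, giving the cis-fused lactone A5.
- Merits: the tether makes the cis relation of aryl and carboxyl unavoidable, the alkene falls into place, and the lactone carbonyl is the C6 carboxyl ready for the same homologation. After ring opening and O-methylation the arene is the resorcinol dimethyl ether of 12.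
- Weak points: the absolute configuration must already sit in the quaternary centre of A4, and making that ester enantioselectively is a problem as large as the one being solved. The attacking carbon is ortho to a weakly donating acyloxy group. The cation can lose a proton to a diene or be attacked at its tertiary end C3, and the Lewis acid invites Fries migration.
- Comparison: from A5 onward the two routes coincide, so this road would replace steps 1 to 7 only. It is equal in relative stereocontrol, but the chosen plan has a cheap and defined source of absolute configuration.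

**Alternative 3:** The C1–aryl and C6–CH3 bonds would both be cut. The methyl ate complex of dienyl boronic ester A6 would couple with aryl triflate A7 under Pd(OAc)2 and a MandyPhos ligand. Methyl would migrate from boron to C6 while the aryl group adds to C1 on the opposite face, giving tertiary boronate A8.
- Merits: three components and both stereocentres from one catalytic step. The tertiary boronate could be turned with retention into a vinyl-bearing quaternary carbon (Zweifel olefination) and joined to a coumarin B halide, far shorter than the present route and without homologation.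
- Weak points: conjunctive coupling is established for simple vinyl boron ate complexes. Here the migration terminus is a ring carbon of a conjugated diene, the resulting allylpalladium can couple at C1 or C3, methyl migrates reluctantly, and the electron-rich ortho-substituted triflate adds slowly to zerovalent palladium. Enantio- and regiocontrol on this substrate class are untested.
- Comparison: in step count this road is clearly better and would be preferred if its key step worked. The chosen plan sets against it that each of its steps has a close precedent on the same bond type.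

Key step: step 14

Remark: CIP descriptors change along the route ((1S,2S) in acid 12, (1R,2R) from ester 16 on) only because substituent priorities change; the arrangement set in step 7 is carried through untouched. The enantiomeric purity of commercial (R)-linalool limits that of the target.

## Route

Step 1
Reactants: 1 (R)-linalool, (3R)-3,7-dimethylocta-1,6-dien-3-ol
Product: 2 (5R)-5-ethenyl-5-methyloxolan-2-ol (lactol; both anomers)
Conditions: O3 (1 equiv), CH2Cl2–MeOH, −78 °C; then Me2S, −78 °C to rt
Reagents that add atoms: ozone, O=[O+][O-]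
Why: Ozonolysis with one equivalent of ozone cleaves the electron-rich trisubstituted alkene well before the monosubstituted vinyl group, and the hydroxy aldehyde closes to the five-membered lactol. The carbinol stereocentre is not touched.

Step 2
Reactants: 2 (5R)-5-ethenyl-5-methyloxolan-2-ol
Product: 4 (6R)-6-ethenyl-6-methyloxan-2-ol (lactol; both anomers), via enol ether 3 (not isolated)
Conditions: Ph3P(CH2OMe)Cl, KOtBu, THF, 0 °C to rt; then 1 M HCl, 0 °C to rt
Reagents that add atoms: (methoxymethyl)triphenylphosphonium chloride, COC[P+](c1ccccc1)(c1ccccc1)c1ccccc1.[Cl-]; water, O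
Why: Wittig reaction of the lactol through its open hydroxy aldehyde with excess methoxymethylidene ylide, then enol ether hydrolysis in the same flask. The aldehyde, one carbon longer, closes onto the tertiary hydroxyl as the six-membered lactol.

Step 3
Reactants: 4 (6R)-6-ethenyl-6-methyloxan-2-ol
Product: 5 (6R)-6-ethenyl-6-methyloxan-2-one
Conditions: TEMPO ((2,2,6,6-tetramethylpiperidin-1-yl)oxyl, cat.), PhI(OAc)2, CH2Cl2, rt
Reagents that add atoms: none
Why: Oxoammonium oxidation of a lactol to the lactone. The near-neutral medium leaves the vinyl group and the tertiary allylic C–O bond alone.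

Step 4
Reactants: 5 (6R)-6-ethenyl-6-methyloxan-2-one
Product: 6 (6R)-6-ethenyl-3,6-dimethyloxan-2-one (both C3 epimers)
Conditions: LiN(iPr)2, THF, −78 °C; MeI, −78 to −40 °C
Reagents that add atoms: iodomethane, CI
Why: Lactone enolate alkylation. The configuration at C3 is irrelevant because this carbon becomes trigonal in step 7.

Step 5
Reactants: 7 2,4-dimethoxybenzaldehyde
Product: 8 1-ethenyl-2,4-dimethoxybenzene
Conditions: Ph3PCH3Br, KOtBu, THF, 0 °C to rt
Reagents that add atoms: methyltriphenylphosphonium bromide, C[P+](c1ccccc1)(c1ccccc1)c1ccccc1.[Br-]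
Why: Wittig methylenation of an aromatic aldehyde.

Step 6
Reactants: 6 (6R)-6-ethenyl-3,6-dimethyloxan-2-one; 8 1-ethenyl-2,4-dimethoxybenzene (excess)
Product: 9 (6R)-6-[(E)-2-(2,4-dimethoxyphenyl)ethenyl]-3,6-dimethyloxan-2-one (both C3 epimers)
Conditions: second-generation Hoveyda–Grubbs catalyst RuCl2(=CH-C6H4-2-OiPr)(H2IMes) (5 mol %; H2IMes = 1,3-dimesitylimidazolidin-2-ylidene), CH2Cl2, 40 °C, under argon flow
Reagents that add atoms: none
Why: Olefin cross-metathesis between a styrene and a vinyl group on a fully substituted, oxygen-bearing carbon that cannot homodimerise. The bulky neighbour makes the E alkene the only accessible product, and the ruthenium carbene does not ionise the tertiary allylic C–O bond, so the stereocentre is safe.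

Step 7
Reactants: 9 (6R)-6-[(E)-2-(2,4-dimethoxyphenyl)ethenyl]-3,6-dimethyloxan-2-one
Product: 12 (1S,2S)-2-(2,4-dimethoxyphenyl)-1,4-dimethylcyclohex-3-ene-1-carboxylic acid (aryl cis to carboxyl), via silyl ketene acetal 10 (not isolated), via trimethylsilyl ester 11 (not isolated)
Conditions: LiN(iPr)2, Me3SiCl–Et3N, THF, −78 °C to rt; toluene, 90 °C; aqueous citric acid work-up
Reagents that add atoms: none
Why: Ireland–Claisen rearrangement of a lactone silyl ketene acetal. The endocyclic ketene acetal and the two-carbon tether allow only a boat transition state, in which the E styryl group places aryl at C1 cis to the carboxyl at C6. The (R) carbinol centre is transferred suprafacially to both new stereocentres, giving the (1R,6R) sense of the target.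

Step 8
Reactants: 12 (1S,2S)-2-(2,4-dimethoxyphenyl)-1,4-dimethylcyclohex-3-ene-1-carboxylic acid
Product: 14 2-diazo-1-[(1S,2S)-2-(2,4-dimethoxyphenyl)-1,4-dimethylcyclohex-3-en-1-yl]ethan-1-one, via acid chloride 13 (not isolated)
Conditions: (COCl)2, DMF (cat.), CH2Cl2, 0 °C to rt; evaporate; CH2N2 (excess), Et2O, 0 °C
Reagents that add atoms: diazomethane, C=[N+]=[N-]
Why: Acid chloride formation and acylation of diazomethane, the first stage of the Arndt–Eistert homologation. A second equivalent of diazomethane takes up the HCl.

Step 9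
Reactants: 14 2-diazo-1-[(1S,2S)-2-(2,4-dimethoxyphenyl)-1,4-dimethylcyclohex-3-en-1-yl]ethan-1-one
Product: 16 prop-2-enyl 2-[(1R,2R)-2-(2,4-dimethoxyphenyl)-1,4-dimethylcyclohex-3-en-1-yl]acetate, via ketene 15 (not isolated)
Conditions: PhCO2Ag (cat.), Et3N, allyl alcohol, THF, rt, dark
Reagents that add atoms: allyl alcohol, C=CCO
Why: Silver-catalysed Wolff rearrangement. The quaternary carbon migrates with retention and allyl alcohol traps the ketene, giving an ester that can later be removed without hydroxide or acid.

Step 10
Reactants: 16 prop-2-enyl 2-[(1R,2R)-2-(2,4-dimethoxyphenyl)-1,4-dimethylcyclohex-3-en-1-yl]acetate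
Product: 17 prop-2-enyl 2-[(1R,2R)-2-(5-formyl-2,4-dimethoxyphenyl)-1,4-dimethylcyclohex-3-en-1-yl]acetate
Conditions: POCl3, DMF, 0 to 60 °C; then aqueous NaOAc
Reagents that add atoms: N,N-dimethylformamide, CN(C)C=O; water, O
Why: Vilsmeier–Haack formylation at the ring carbon para to one methoxy group and ortho to the other, the only unhindered doubly activated site. The isolated ring alkene is not nucleophilic enough to compete.

Step 11
Reactants: 17 prop-2-enyl 2-[(1R,2R)-2-(5-formyl-2,4-dimethoxyphenyl)-1,4-dimethylcyclohex-3-en-1-yl]acetate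
Product: 18 prop-2-enyl 2-[(1R,2R)-2-(5-formyl-4-hydroxy-2-methoxyphenyl)-1,4-dimethylcyclohex-3-en-1-yl]acetate
Conditions: BCl3, CH2Cl2, −78 to 0 °C; aqueous NaHCO3
Reagents that add atoms: none
Why: Chelation-controlled ether cleavage. BCl3 bound to the aldehyde oxygen removes only the methyl ether ortho to it, so the other methoxy group remains as the C7 methoxy of coumarin A.

Step 12
Reactants: 18 prop-2-enyl 2-[(1R,2R)-2-(5-formyl-4-hydroxy-2-methoxyphenyl)-1,4-dimethylcyclohex-3-en-1-yl]acetate
Product: 20 prop-2-enyl 2-[(1R,2R)-2-(7-methoxy-2-oxo-2H-chromen-6-yl)-1,4-dimethylcyclohex-3-en-1-yl]acetate, via cinnamate 19 (not isolated)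
Conditions: Ph3P=CHCO2Et, PhNEt2, reflux
Reagents that add atoms: ethyl (triphenylphosphoranylidene)acetate, CCOC(=O)C=P(c1ccccc1)(c1ccccc1)c1ccccc1
Why: Wittig olefination of the salicylaldehyde, then thermal E to Z isomerisation and lactonisation in boiling N,N-diethylaniline, the standard one-flask coumarin synthesis. The allyl ester and the ring alkene are thermally inert here.

Step 13
Reactants: 20 prop-2-enyl 2-[(1R,2R)-2-(7-methoxy-2-oxo-2H-chromen-6-yl)-1,4-dimethylcyclohex-3-en-1-yl]acetate
Product: 21 2-[(1R,2R)-2-(7-methoxy-2-oxo-2H-chromen-6-yl)-1,4-dimethylcyclohex-3-en-1-yl]acetic acid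
Conditions: Pd(PPh3)4 (5 mol %), morpholine, THF, rt
Reagents that add atoms: none
Why: Allyl ester cleavage by zerovalent palladium through a π-allyl complex that morpholine captures. The neutral conditions spare the coumarin lactone.

Step 14
Reactants: 21 2-[(1R,2R)-2-(7-methoxy-2-oxo-2H-chromen-6-yl)-1,4-dimethylcyclohex-3-en-1-yl]acetic acid; 22 3-methoxy-2-(trimethylsilyl)phenyl trifluoromethanesulfonate
Product: 25 1-(2-hydroxy-6-methoxyphenyl)-2-[(1R,2R)-2-(7-methoxy-2-oxo-2H-chromen-6-yl)-1,4-dimethylcyclohex-3-en-1-yl]ethan-1-one, via 3-methoxybenzyne 23 (not isolated), via aryl anion 24 (not isolated)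
Conditions: CsF, THF, 125 °C (sealed tube)
Reagents that add atoms: none
Why: Fluoride removes the silyl group of 22 and triflate leaves, giving 3-methoxybenzyne 23, while the acid is present as its caesium carboxylate. The carboxylate oxygen adds to the aryne carbon remote from methoxy, because the developing aryl anion then sits next to the inductively withdrawing methoxy group (aryl anion 24). This anion attacks its own ester carbonyl through a four-centre transition structure, and cleavage of the acyl C–O bond moves the acyl group from oxygen to carbon, leaving the caesium phenoxide of 25. The closest known reaction type is the fluoride-induced insertion of arynes into the C–O bond of carboxylic acids to give ortho-hydroxyaryl ketones, run hot in THF so that acyl transfer outruns protonation of the aryl anion. Two skeletal bonds form (O–C8a and Cb–C8 of the later coumarin B); no ring closes and no stereocentre is made or touched. The required regiochemistry is secured by the methoxy group flanking the triple bond. C-acylation over simple O-arylation is favoured by the aprotic medium, in which the only acidic proton has been consumed in forming the carboxylate. The coumarin lactone and the ring alkene should remain spectators because the carboxylate is by far the best nucleophile present.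

Step 15
Reactants: 25 1-(2-hydroxy-6-methoxyphenyl)-2-[(1R,2R)-2-(7-methoxy-2-oxo-2H-chromen-6-yl)-1,4-dimethylcyclohex-3-en-1-yl]ethan-1-one
Product: 26 2-hydroxy-4-methoxy-3-{2-[(1R,2R)-2-(7-methoxy-2-oxo-2H-chromen-6-yl)-1,4-dimethylcyclohex-3-en-1-yl]acetyl}benzaldehyde
Conditions: MgCl2 (anhydrous), Et3N, (CH2O)n, MeCN, reflux
Reagents that add atoms: formaldehyde (as paraformaldehyde), C=O
Why: Magnesium-mediated ortho-formylation of a phenol (Casnati–Skattebøl type). Formaldehyde is delivered within the magnesium phenoxide to the only free ortho carbon, which is also para to methoxy, and a second formaldehyde oxidises the benzylic alkoxide to the aldehyde.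

Step 16
Reactants: 26 2-hydroxy-4-methoxy-3-{2-[(1R,2R)-2-(7-methoxy-2-oxo-2H-chromen-6-yl)-1,4-dimethylcyclohex-3-en-1-yl]acetyl}benzaldehyde
Product: 28 7-methoxy-8-{2-[(1R,2R)-2-(7-methoxy-2-oxo-2H-chromen-6-yl)-1,4-dimethylcyclohex-3-en-1-yl]acetyl}-2H-chromen-2-one, via cinnamate 27 (not isolated)
Conditions: Ph3P=CHCO2Et, PhNEt2, reflux
Reagents that add atoms: ethyl (triphenylphosphoranylidene)acetate, CCOC(=O)C=P(c1ccccc1)(c1ccccc1)c1ccccc1
Why: The same Wittig olefination and thermal lactonisation as in step 12. The stabilised ylide takes the aldehyde and ignores the hindered ketone, and with Cb still a ketone no 1,5-diene is exposed to the heat.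

Step 17
Reactants: 28 7-methoxy-8-{2-[(1R,2R)-2-(7-methoxy-2-oxo-2H-chromen-6-yl)-1,4-dimethylcyclohex-3-en-1-yl]acetyl}-2H-chromen-2-one
Product: 29 8-{1-hydroxy-2-[(1R,2R)-2-(7-methoxy-2-oxo-2H-chromen-6-yl)-1,4-dimethylcyclohex-3-en-1-yl]ethyl}-7-methoxy-2H-chromen-2-one (both carbinol epimers)
Conditions: NaBH4, CeCl3·7H2O, MeOH–THF, 0 °C
Reagents that add atoms: none
Why: Luche reduction delivers hydride 1,2 to the ketone and leaves the two conjugated coumarin lactones alone. The configuration of the new carbinol is irrelevant because it is removed in step 18.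

Step 18
Reactants: 29 8-{1-hydroxy-2-[(1R,2R)-2-(7-methoxy-2-oxo-2H-chromen-6-yl)-1,4-dimethylcyclohex-3-en-1-yl]ethyl}-7-methoxy-2H-chromen-2-one
Product: 30 7-methoxy-8-{(E)-2-[(1R,2R)-2-(7-methoxy-2-oxo-2H-chromen-6-yl)-1,4-dimethylcyclohex-3-en-1-yl]ethenyl}-2H-chromen-2-one
Conditions: Burgess reagent (methyl N-(triethylammoniosulfonyl)carbamate), toluene, 70 °C
Reagents that add atoms: none
Why: Burgess dehydration by intramolecular syn-elimination of the sulfamate. Only Ca carries β-hydrogens, and the conformer with the quaternary carbon anti to the aryl group gives the E alkene. The proton is removed within the ion pair, so no free cation is left for the ring alkene to trap.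

## Compound list

1 | (R)-linalool, (3R)-3,7-dimethylocta-1,6-dien-3-ol | CC(C)=CCC[C@@](C)(O)C=C | starting material
2 | (5R)-5-ethenyl-5-methyloxolan-2-ol (anomers) | OC1CC[C@@](C)(O1)C=C | intermediate
3 | (3R)-7-methoxy-3-methylhepta-1,6-dien-3-ol (E/Z enol ether) | COC=CCC[C@@](C)(O)C=C | intermediate
4 | (6R)-6-ethenyl-6-methyloxan-2-ol (anomers) | OC1CCC[C@@](C)(O1)C=C | intermediate
5 | (6R)-6-ethenyl-6-methyloxan-2-one | O=C1CCC[C@@](C)(O1)C=C | intermediate
6 | (6R)-6-ethenyl-3,6-dimethyloxan-2-one (C3 epimers) | CC1CC[C@@](C)(OC1=O)C=C | intermediate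
7 | 2,4-dimethoxybenzaldehyde | COc1ccc(C=O)c(OC)c1 | starting material
8 | 1-ethenyl-2,4-dimethoxybenzene | COc1ccc(C=C)c(OC)c1 | intermediate
9 | (6R)-6-[(E)-2-(2,4-dimethoxyphenyl)ethenyl]-3,6-dimethyloxan-2-one (C3 epimers) | CC1CC[C@@](C)(OC1=O)/C=C/c1ccc(OC)cc1OC | intermediate
10 | ({(2R)-2-[(E)-2-(2,4-dimethoxyphenyl)ethenyl]-2,5-dimethyl-3,4-dihydro-2H-pyran-6-yl}oxy)trimethylsilane | CC1=C(O[Si](C)(C)C)O[C@](C)(CC1)/C=C/c1ccc(OC)cc1OC | intermediate
11 | trimethylsilyl (1S,2S)-2-(2,4-dimethoxyphenyl)-1,4-dimethylcyclohex-3-ene-1-carboxylate | COc1ccc([C@@H]2C=C(C)CC[C@]2(C)C(=O)O[Si](C)(C)C)c(OC)c1 | intermediate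
12 | (1S,2S)-2-(2,4-dimethoxyphenyl)-1,4-dimethylcyclohex-3-ene-1-carboxylic acid | COc1ccc([C@@H]2C=C(C)CC[C@]2(C)C(=O)O)c(OC)c1 | intermediate
13 | (1S,2S)-2-(2,4-dimethoxyphenyl)-1,4-dimethylcyclohex-3-ene-1-carbonyl chloride | COc1ccc([C@@H]2C=C(C)CC[C@]2(C)C(=O)Cl)c(OC)c1 | intermediate
14 | 2-diazo-1-[(1S,2S)-2-(2,4-dimethoxyphenyl)-1,4-dimethylcyclohex-3-en-1-yl]ethan-1-one | COc1ccc([C@@H]2C=C(C)CC[C@]2(C)C(=O)C=[N+]=[N-])c(OC)c1 | intermediate
15 | 2-[2-(2,4-dimethoxyphenyl)-1,4-dimethylcyclohex-3-en-1-yl]ethenone (ketene, ring configuration of 14) | COc1ccc([C@@H]2C=C(C)CC[C@]2(C)C=C=O)c(OC)c1 | intermediate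
16 | prop-2-enyl 2-[(1R,2R)-2-(2,4-dimethoxyphenyl)-1,4-dimethylcyclohex-3-en-1-yl]acetate | COc1ccc([C@@H]2C=C(C)CC[C@]2(C)CC(=O)OCC=C)c(OC)c1 | intermediate
17 | prop-2-enyl 2-[(1R,2R)-2-(5-formyl-2,4-dimethoxyphenyl)-1,4-dimethylcyclohex-3-en-1-yl]acetate | COc1cc(OC)c(C=O)cc1[C@@H]1C=C(C)CC[C@]1(C)CC(=O)OCC=C | intermediate
18 | prop-2-enyl 2-[(1R,2R)-2-(5-formyl-4-hydroxy-2-methoxyphenyl)-1,4-dimethylcyclohex-3-en-1-yl]acetate | COc1cc(O)c(C=O)cc1[C@@H]1C=C(C)CC[C@]1(C)CC(=O)OCC=C | intermediate
19 | ethyl (E)-3-[2-hydroxy-4-methoxy-5-{(1R,6R)-3,6-dimethyl-6-[2-oxo-2-(prop-2-enyloxy)ethyl]cyclohex-2-en-1-yl}phenyl]prop-2-enoate | CCOC(=O)/C=C/c1cc([C@@H]2C=C(C)CC[C@]2(C)CC(=O)OCC=C)c(OC)cc1O | intermediate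
20 | prop-2-enyl 2-[(1R,2R)-2-(7-methoxy-2-oxo-2H-chromen-6-yl)-1,4-dimethylcyclohex-3-en-1-yl]acetate | COc1cc2oc(=O)ccc2cc1[C@@H]1C=C(C)CC[C@]1(C)CC(=O)OCC=C | intermediate
21 | 2-[(1R,2R)-2-(7-methoxy-2-oxo-2H-chromen-6-yl)-1,4-dimethylcyclohex-3-en-1-yl]acetic acid | COc1cc2oc(=O)ccc2cc1[C@@H]1C=C(C)CC[C@]1(C)CC(=O)O | intermediate
22 | 3-methoxy-2-(trimethylsilyl)phenyl trifluoromethanesulfonate | COc1cccc(OS(=O)(=O)C(F)(F)F)c1[Si](C)(C)C | starting material
23 | 3-methoxybenzyne (1-methoxy-2,3-didehydrobenzene) | COC1=CC=CC#C1 | intermediate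
24 | caesium 2-methoxy-6-({2-[(1R,2R)-2-(7-methoxy-2-oxo-2H-chromen-6-yl)-1,4-dimethylcyclohex-3-en-1-yl]acetyl}oxy)benzen-1-ide | COc1cc2oc(=O)ccc2cc1[C@@H]1C=C(C)CC[C@]1(C)CC(=O)Oc1cccc(OC)[c-]1.[Cs+] | intermediate
25 | 1-(2-hydroxy-6-methoxyphenyl)-2-[(1R,2R)-2-(7-methoxy-2-oxo-2H-chromen-6-yl)-1,4-dimethylcyclohex-3-en-1-yl]ethan-1-one | COc1cc2oc(=O)ccc2cc1[C@@H]1C=C(C)CC[C@]1(C)CC(=O)c1c(O)cccc1OC | intermediate
26 | 2-hydroxy-4-methoxy-3-{2-[(1R,2R)-2-(7-methoxy-2-oxo-2H-chromen-6-yl)-1,4-dimethylcyclohex-3-en-1-yl]acetyl}benzaldehyde | COc1cc2oc(=O)ccc2cc1[C@@H]1C=C(C)CC[C@]1(C)CC(=O)c1c(O)c(C=O)ccc1OC | intermediate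
27 | ethyl (E)-3-(2-hydroxy-4-methoxy-3-{2-[(1R,2R)-2-(7-methoxy-2-oxo-2H-chromen-6-yl)-1,4-dimethylcyclohex-3-en-1-yl]acetyl}phenyl)prop-2-enoate | COc1cc2oc(=O)ccc2cc1[C@@H]1C=C(C)CC[C@]1(C)CC(=O)c1c(O)c(/C=C/C(=O)OCC)ccc1OC | intermediate
28 | 7-methoxy-8-{2-[(1R,2R)-2-(7-methoxy-2-oxo-2H-chromen-6-yl)-1,4-dimethylcyclohex-3-en-1-yl]acetyl}-2H-chromen-2-one | COc1cc2oc(=O)ccc2cc1[C@@H]1C=C(C)CC[C@]1(C)CC(=O)c1c(OC)ccc2ccc(=O)oc12 | intermediate
29 | 8-{1-hydroxy-2-[(1R,2R)-2-(7-methoxy-2-oxo-2H-chromen-6-yl)-1,4-dimethylcyclohex-3-en-1-yl]ethyl}-7-methoxy-2H-chromen-2-one (carbinol epimers) | COc1cc2oc(=O)ccc2cc1[C@@H]1C=C(C)CC[C@]1(C)CC(O)c1c(OC)ccc2ccc(=O)oc12 | intermediate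
30 | 7-methoxy-8-{(E)-2-[(1R,2R)-2-(7-methoxy-2-oxo-2H-chromen-6-yl)-1,4-dimethylcyclohex-3-en-1-yl]ethenyl}-2H-chromen-2-one | COc1cc2oc(=O)ccc2cc1[C@@H]1C=C(C)CC[C@]1(C)/C=C/c1c(OC)ccc2ccc(=O)oc12 | target

## Step count and least certain steps

Total: 18 steps. Longest linear sequence: 17 steps (steps 1 to 4 and 6 to 18, from 1).

**Step 14 (key step).** The most likely failure is protonation of the aryl anion before acyl transfer, which stops the reaction at O-arylation. The acyl carbon is a CH2 next to a quaternary centre, so the four-centre addition is slow. An ene reaction of the aryne with the ring alkene and O-arylation of the product phenoxide by excess aryne would also consume material. Fallback, from 21 back to 25: acid 21 is converted with (COCl)2 into 2-[(1R,2R)-2-(7-methoxy-2-oxo-2H-chromen-6-yl)-1,4-dimethylcyclohex-3-en-1-yl]acetyl chloride F1. 1,3-Dimethoxybenzene is lithiated between its methoxy groups with BuLi to (2,6-dimethoxyphenyl)lithium F2 and transmetalated with ZnCl2 to (2,6-dimethoxyphenyl)zinc chloride F3, which does not add to the coumarin. Pd(PPh3)4-catalysed acylation of the zinc reagent with the acid chloride gives the 2,6-dimethoxyphenyl ketone F4. BCl3, bound to the ketone oxygen, then cleaves one of the two flanking methyl ethers to give 25.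

**Step 6.** Metathesis may stall because the vinyl group sits on a fully substituted carbon. Homodimerisation of 8 would then take over, and chelation of the methoxybenzylidene to ruthenium would slow turnover. Fallback, from 6 back to 9: lactone 6 is opened with KOH in aqueous methanol to potassium (5R)-5-hydroxy-2,5-dimethylhept-6-enoate F5. Its free tertiary allylic alcohol, which zerovalent palladium does not ionise, undergoes a Mizoroki–Heck reaction with 1-bromo-2,4-dimethoxybenzene (Pd(OAc)2, P(o-tolyl)3, Et3N, DMF) to give potassium (5R,6E)-7-(2,4-dimethoxyphenyl)-5-hydroxy-2,5-dimethylhept-6-enoate F6. Yamaguchi lactonisation (2,4,6-trichlorobenzoyl chloride, Et3N, 4-(dimethylamino)pyridine) returns to 9.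

**Step 7.** Stereochemical fidelity may be lost, or elimination may occur, through heterolysis of the tertiary cinnamyl-type C–O bond of ketene acetal 10 in place of the concerted shift; the dimethoxyphenyl group stabilises the allyl cation. C-silylation of the enolate would also divert material. Fallback, from 9 back to 12: iBu2AlH reduces 9 to the lactol (6R)-6-[(E)-2-(2,4-dimethoxyphenyl)ethenyl]-3,6-dimethyloxan-2-ol F7. MsCl and Et3N eliminate it to (2R)-2-[(E)-2-(2,4-dimethoxyphenyl)ethenyl]-2,5-dimethyl-3,4-dihydro-2H-pyran F8. Heating this enol ether in base-washed glass effects the neutral, purely thermal carbocyclic Claisen rearrangement of a 2-alkenyl dihydropyran through the same boat array, giving (1S,2S)-2-(2,4-dimethoxyphenyl)-1,4-dimethylcyclohex-3-ene-1-carbaldehyde F9. Pinnick oxidation (NaClO2, NaH2PO4, 2-methylbut-2-ene) gives 12.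

**Step 15.** Formylation may be slow or incomplete because the phenoxide oxygen is held in a six-membered magnesium chelate with the ortho ketone and the ring is less electron-rich than a simple phenol. Prolonged heating would favour O-methoxymethylation. Fallback, from 25 to 30, replacing steps 15 to 18: NaBH4 reduces 25 to 2-{1-hydroxy-2-[(1R,2R)-2-(7-methoxy-2-oxo-2H-chromen-6-yl)-1,4-dimethylcyclohex-3-en-1-yl]ethyl}-3-methoxyphenol F10. Brief dehydration with pyridinium p-toluenesulfonate in toluene at 60 °C gives 3-methoxy-2-{(E)-2-[(1R,2R)-2-(7-methoxy-2-oxo-2H-chromen-6-yl)-1,4-dimethylcyclohex-3-en-1-yl]ethenyl}phenol F11. This electron-rich phenol is formylated under the conditions of step 15 to 2-hydroxy-4-methoxy-3-{(E)-2-[(1R,2R)-2-(7-methoxy-2-oxo-2H-chromen-6-yl)-1,4-dimethylcyclohex-3-en-1-yl]ethenyl}benzaldehyde F12. Wittig olefination and lactonisation at the lowest workable temperature give 30. The price is that a benzylic cation and later the complete 1,5-diene are exposed, which the main line avoids.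

**Step 18.** Substitution may replace elimination (collapse of the sulfamate ion pair to a urethane), or the benzylic cation may be captured by the ring alkene, because the carbinol is flanked by two ortho substituents and its cation is oxygen-stabilised. A free cation would also erode the alkene geometry. Fallback, from 28 to 30: KN(SiMe3)2 in THF at −78 °C, then N-phenylbis(trifluoromethanesulfonimide), converts ketone 28 into (Z)-1-(7-methoxy-2-oxo-2H-chromen-8-yl)-2-[(1S,2R)-2-(7-methoxy-2-oxo-2H-chromen-6-yl)-1,4-dimethylcyclohex-3-en-1-yl]ethenyl trifluoromethanesulfonate F13; aryl ketone enolates form with oxygen cis to the α-substituent. Pd(OAc)2/PPh3-catalysed reduction with formic acid and Bu3N replaces the triflate by hydrogen with retention, which gives the E alkene 30 without any cationic intermediate.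

## Further compounds

F1 | step 14 | 2-[(1R,2R)-2-(7-methoxy-2-oxo-2H-chromen-6-yl)-1,4-dimethylcyclohex-3-en-1-yl]acetyl chloride | COc1cc2oc(=O)ccc2cc1[C@@H]1C=C(C)CC[C@]1(C)CC(=O)Cl
F2 | step 14 | (2,6-dimethoxyphenyl)lithium | COc1cccc(OC)c1[Li]
F3 | step 14 | (2,6-dimethoxyphenyl)zinc chloride | COc1cccc(OC)c1[Zn]Cl
F4 | step 14 | 1-(2,6-dimethoxyphenyl)-2-[(1R,2R)-2-(7-methoxy-2-oxo-2H-chromen-6-yl)-1,4-dimethylcyclohex-3-en-1-yl]ethan-1-one | COc1cc2oc(=O)ccc2cc1[C@@H]1C=C(C)CC[C@]1(C)CC(=O)c1c(OC)cccc1OC
F5 | step 6 | potassium (5R)-5-hydroxy-2,5-dimethylhept-6-enoate | CC(CC[C@@](C)(O)C=C)C(=O)[O-].[K+]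
F6 | step 6 | potassium (5R,6E)-7-(2,4-dimethoxyphenyl)-5-hydroxy-2,5-dimethylhept-6-enoate | CC(CC[C@@](C)(O)/C=C/c1ccc(OC)cc1OC)C(=O)[O-].[K+]
F7 | step 7 | (6R)-6-[(E)-2-(2,4-dimethoxyphenyl)ethenyl]-3,6-dimethyloxan-2-ol | CC1CC[C@@](C)(OC1O)/C=C/c1ccc(OC)cc1OC
F8 | step 7 | (2R)-2-[(E)-2-(2,4-dimethoxyphenyl)ethenyl]-2,5-dimethyl-3,4-dihydro-2H-pyran | CC1=CO[C@](C)(CC1)/C=C/c1ccc(OC)cc1OC
F9 | step 7 | (1S,2S)-2-(2,4-dimethoxyphenyl)-1,4-dimethylcyclohex-3-ene-1-carbaldehyde | COc1ccc([C@@H]2C=C(C)CC[C@]2(C)C=O)c(OC)c1
F10 | step 15 | 2-{1-hydroxy-2-[(1R,2R)-2-(7-methoxy-2-oxo-2H-chromen-6-yl)-1,4-dimethylcyclohex-3-en-1-yl]ethyl}-3-methoxyphenol | COc1cc2oc(=O)ccc2cc1[C@@H]1C=C(C)CC[C@]1(C)CC(O)c1c(O)cccc1OC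
F11 | step 15 | 3-methoxy-2-{(E)-2-[(1R,2R)-2-(7-methoxy-2-oxo-2H-chromen-6-yl)-1,4-dimethylcyclohex-3-en-1-yl]ethenyl}phenol | COc1cc2oc(=O)ccc2cc1[C@@H]1C=C(C)CC[C@]1(C)/C=C/c1c(O)cccc1OC
F12 | step 15 | 2-hydroxy-4-methoxy-3-{(E)-2-[(1R,2R)-2-(7-methoxy-2-oxo-2H-chromen-6-yl)-1,4-dimethylcyclohex-3-en-1-yl]ethenyl}benzaldehyde | COc1cc2oc(=O)ccc2cc1[C@@H]1C=C(C)CC[C@]1(C)/C=C/c1c(O)c(C=O)ccc1OC
F13 | step 18 | (Z)-1-(7-methoxy-2-oxo-2H-chromen-8-yl)-2-[(1S,2R)-2-(7-methoxy-2-oxo-2H-chromen-6-yl)-1,4-dimethylcyclohex-3-en-1-yl]ethenyl trifluoromethanesulfonate | COc1cc2oc(=O)ccc2cc1[C@@H]1C=C(C)CC[C@]1(C)/C=C(\OS(=O)(=O)C(F)(F)F)c1c(OC)ccc2ccc(=O)oc12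
A1 | alternative 1 | 2-methyl-5-oxohexanal | CC(=O)CCC(C)C=O
A2 | alternative 1 | 2,4-dimethoxy-1-[(E)-2-nitroethenyl]benzene | COc1ccc(/C=C/[N+](=O)[O-])c(OC)c1
A3 | alternative 1 | 2-(2,4-dimethoxyphenyl)-4-hydroxy-1,4-dimethyl-3-nitrocyclohexane-1-carbaldehyde (aryl cis to formyl) | O=C[C@@]1(C)CCC(C)(O)C([N+](=O)[O-])[C@H]1c1ccc(OC)cc1OC
A4 | alternative 2 | 3-methoxyphenyl 4-hydroxy-1,4-dimethylcyclohex-2-ene-1-carboxylate (quaternary centre as in the target) | COc1cccc(OC(=O)[C@@]2(C)CCC(C)(O)C=C2)c1
A5 | alternative 2 | cis-fused 3-methoxy-6a,9-dimethyl-6a,7,8,10a-tetrahydrobenzo[c]chromen-6-one | COc1ccc2[C@@H]3C=C(C)CC[C@]3(C)C(=O)Oc2c1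
A6 | alternative 3 | 4,4,5,5-tetramethyl-2-(4-methylcyclohexa-1,3-dien-1-yl)-1,3,2-dioxaborolane | CC1=CC=C(B2OC(C)(C)C(C)(C)O2)CC1
A7 | alternative 3 | 2,4-dimethoxyphenyl trifluoromethanesulfonate | COc1ccc(OS(=O)(=O)C(F)(F)F)c(OC)c1
A8 | alternative 3 | 2-[2-(2,4-dimethoxyphenyl)-1,4-dimethylcyclohex-3-en-1-yl]-4,4,5,5-tetramethyl-1,3,2-dioxaborolane (boron cis, methyl trans to aryl) | COc1ccc([C@@H]2C=C(C)CC[C@]2(C)B3OC(C)(C)C(C)(C)O3)c(OC)c1
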